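**Plan**

1. Numbering used below: decalin C1–C10 (gem-dimethyl on C4, methyl on C8 and C10), chain C11–C16, hydroxymethyl carbon C21 on C13, lactone C17–C20. The descriptors of the target correspond to 5R,10S, which is a cis-fused decalin (10-CH3 and 5-H on the same face).
2. Enabling feature: ring B is a cyclohexene whose C8=C9 bond lies between C7 and the quaternary C10. That is the retron of a [4+2] addition of a C7=C8–C9=C10 diene to a C5=C6 alkene, with C1–C4 of ring A as the tether; the cis fusion corresponds to a diene whose tether is cis to C8.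
3. Retrosynthesis, in order: C16–C17 (Suzuki), C15=C16 (boron-Wittig), C12–C13 (B-alkyl Suzuki), C11=C12 (methylenation), then C6–C7 and C5–C10 together (intramolecular Diels–Alder, with a formyl group on C6 as removable activator), then C5=C6 (Wittig), C3–C4 (nitrile alkylation), C10–CH3 (Negishi), C8–C9 (carbomagnesiation), C9–C11 (formaldehyde).
4. Forward: an acyclic trienal is built in six steps; rings A and B close together in step 7; the C6 formyl group is removed; the chain is joined at C12–C13, extended at C16 and capped with the lactone.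
5. Stereochemistry: the C5/C10 relative configuration comes from the diene geometry (steps 2 and 3) and the absolute configuration from the (2R,5R)-imidazolidinone catalyst in step 7. C13=C14 comes from trans-hydroalumination/iodination (step 12) and C15=C16 from the boron-Wittig reaction (step 15).

Key step: step 7

**Route**

Step 1
Reactants: 1 5-chloropent-1-yne
Product: 3 6-chlorohex-2-yn-1-ol, via lithium acetylide 2 (not isolated)
Conditions: n-BuLi, THF, −78 °C; (CH2O)n, −78 °C → rt; H2O
Reagents that add atoms: paraformaldehyde (as formaldehyde) C=O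
Why: Addition of a lithium acetylide to formaldehyde (acetylide hydroxymethylation) is reliable, and the primary alkyl chloride is inert to the acetylide at this temperature.

Step 2
Reactants: 3 6-chlorohex-2-yn-1-ol
Product: 5 (2Z)-6-chloro-3-iodo-2-(prop-1-en-2-yl)hex-2-en-1-ol, via magnesium chelate 4 (not isolated)
Conditions: CH2=C(CH3)MgBr (3.5 equiv), CuI (10 mol%), THF, 0 °C → reflux; then I2, −40 → 0 °C; aq Na2S2O3
Reagents that add atoms: isopropenylmagnesium bromide C=C(C)[Mg]Br; iodine II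
Why: Alkoxide-directed anti-carbomagnesiation of a 2-alkyn-1-ol should deliver the alkenyl group to the proximal alkyne carbon (C9) and place magnesium on C10 cis to CH2O in a five-membered chelate, and iodinolysis with retention then fixes the tetrasubstituted C9=C10 geometry (iodine cis to CH2OH, the C1 chain cis to the isopropenyl group).

Step 3
Reactants: 5 (2Z)-6-chloro-3-iodo-2-(prop-1-en-2-yl)hex-2-en-1-ol
Product: 6 (2E)-6-chloro-3-methyl-2-(prop-1-en-2-yl)hex-2-en-1-ol
Conditions: Me2Zn (3 equiv), Pd(dppf)Cl2 (5 mol%), THF, 60 °C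
Reagents that add atoms: dimethylzinc C[Zn]C
Why: Negishi coupling of an alkenyl iodide proceeds with retention, so the new C10 methyl group ends cis to CH2OH and the C1–C3 chain stays cis to C8; this catalyst does not insert into the primary C–Cl bond and the hydroxyl is carried as its zinc alkoxide.

Step 4
Reactants: 6 (2E)-6-chloro-3-methyl-2-(prop-1-en-2-yl)hex-2-en-1-ol; 7 2-methylpropanenitrile
Product: 9 (6E)-8-hydroxy-2,2,6-trimethyl-7-(prop-1-en-2-yl)oct-6-enenitrile, via lithiated nitrile 8 (not isolated)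
Conditions: 7 (3.3 equiv), LiN(i-Pr)2 (3.2 equiv), THF, −78 °C; then 6, DMPU, NaI (10 mol%), −78 → 40 °C; H2O
Reagents that add atoms: none
Why: SN2 alkylation of the lithiated tertiary nitrile with the primary chloride builds the quaternary C4 with both methyl groups in one operation, the hydroxyl being masked in the flask as its lithium alkoxide.

Step 5
Reactants: 9 (6E)-8-hydroxy-2,2,6-trimethyl-7-(prop-1-en-2-yl)oct-6-enenitrile
Product: 11 (6E)-8-hydroxy-2,2,6-trimethyl-7-(prop-1-en-2-yl)oct-6-enal, via aldimine 10 (not isolated)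
Conditions: i-Bu2AlH (2.5 equiv), CH2Cl2, −78 → 0 °C; then aq tartaric acid, rt
Reagents that add atoms: water O
Why: i-Bu2AlH adds once to the hindered nitrile to give an N-aluminio aldimine that is hydrolysed on mildly acidic work-up (partial reduction of a nitrile to an aldehyde); the excess hydride only deprotonates the alcohol.

Step 6
Reactants: 11 (6E)-8-hydroxy-2,2,6-trimethyl-7-(prop-1-en-2-yl)oct-6-enal
Product: 12 (2E,8E)-10-hydroxy-4,4,8-trimethyl-9-(prop-1-en-2-yl)deca-2,8-dienal
Conditions: Ph3P=CHCHO (1.5 equiv), toluene, 80 °C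
Reagents that add atoms: (triphenylphosphoranylidene)acetaldehyde O=CC=P(c1ccccc1)(c1ccccc1)c1ccccc1
Why: Wittig olefination with the stabilised formylmethylene ylide should give the (E)-enal (C5=C6) without a second homologation, and the temperature is kept below the range in which the hindered triene is expected to cyclise without a catalyst.

Step 7
Reactants: 12 (2E,8E)-10-hydroxy-4,4,8-trimethyl-9-(prop-1-en-2-yl)deca-2,8-dienal
Product: 15 (1R,4aS,8aR)-4-(hydroxymethyl)-3,4a,8,8-tetramethyl-1,2,4a,5,6,7,8,8a-octahydronaphthalene-1-carbaldehyde, via trienal iminium ion 13 (not isolated), via cycloadduct iminium ion 14 (not isolated)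
Conditions: (2R,5R)-5-benzyl-2-tert-butyl-3-methylimidazolidin-4-one (20 mol%), CF3CO2H (20 mol%), MeCN/H2O 95:5, 0 °C → rt
Reagents that add atoms: none
Why: The amine salt condenses with the enal to the (E)-iminium ion 13, whose lowered LUMO should allow a concerted but asynchronous [4+2] cycloaddition of the C5=C6 dienophile with the tethered C7=C8–C9=C10 diene near room temperature, far below the temperatures of thermal [1,5]-hydrogen shifts in the cis-substituted diene, and hydrolysis of the adduct iminium ion 14 releases 15 and the catalyst. The closest known reaction type is the imidazolidinone-catalysed intramolecular Diels–Alder reaction of (E)-deca-2,7,9-trienals to octalin carbaldehydes. Ring B is the cyclohexene closed by the cycloaddition itself (bonds C6–C7 and C5–C10), and ring A is closed in the same event as a six-membered carbocycle because the four-carbon tether C1–C4 joins the diene terminus C10 to the dienophile carbon C5 (type 1 mode, fused bicyclo[4.4.0] product). The relative configuration at C5 and C10 is controlled by the diene geometry: the tether is cis to C8 on the C9=C10 bond, and for such a diene only the transition state with the tether exo and the iminium group endo is geometrically accessible, which gives the cis ring fusion (10-methyl and 5-H syn) and the trans C5/C6 relationship. The absolute configuration is controlled by the catalyst, whose benzyl group shields the C6-si face of the (E)-iminium ion so that the diene adds to the C6-re/C5-re face, which makes C5 R and C10 S (and C6 R, erased in step 8). The step needs facial selectivity, cis over trans fusion and the absence of an uncatalysed racemic background reaction, which are secured respectively by the catalyst, by the tetrasubstituted diene geometry fixed in steps 2 and 3, and by the low temperature at which only the iminium-activated dienophile should react, the gem-dimethyl group on C4 and the electron-rich trialkyl diene assisting ring closure.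

Step 8
Reactants: 15 (1R,4aS,8aR)-4-(hydroxymethyl)-3,4a,8,8-tetramethyl-1,2,4a,5,6,7,8,8a-octahydronaphthalene-1-carbaldehyde
Product: 16 [(4aR,8aS)-2,5,5,8a-tetramethyl-3,4,4a,5,6,7,8,8a-octahydronaphthalen-1-yl]methanol
Conditions: RhCl(PPh3)3 (1.1 equiv), PhCN, 130 °C
Reagents that add atoms: none
Why: Tsuji–Wilkinson decarbonylation replaces the formyl group by hydrogen and so erases the activating group and the C6 stereocentre, while the tetrasubstituted C8=C9 bond is too hindered to be isomerised and C5 and C10 are untouched.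

Step 9
Reactants: 16 [(4aR,8aS)-2,5,5,8a-tetramethyl-3,4,4a,5,6,7,8,8a-octahydronaphthalen-1-yl]methanol
Product: 17 (4aR,8aS)-2,5,5,8a-tetramethyl-3,4,4a,5,6,7,8,8a-octahydronaphthalene-1-carbaldehyde
Conditions: MnO2 (20 equiv), CH2Cl2, rt
Reagents that add atoms: none
Why: Oxidation of a primary allylic alcohol with MnO2 is chemoselective and should give the conjugated C11 aldehyde without touching the ring alkene or the ring-fusion centres.

Step 10
Reactants: 17 (4aR,8aS)-2,5,5,8a-tetramethyl-3,4,4a,5,6,7,8,8a-octahydronaphthalene-1-carbaldehyde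
Product: 18 (4aR,8aS)-1-ethenyl-2,5,5,8a-tetramethyl-3,4,4a,5,6,7,8,8a-octahydronaphthalene
Conditions: Ph3PCH3Br, KOt-Bu, THF, 0 °C → rt
Reagents that add atoms: methyltriphenylphosphonium bromide C[P+](c1ccccc1)(c1ccccc1)c1ccccc1.[Br-]
Why: Wittig methylenation of the aldehyde installs C12 as the terminus of a vinyl group on C9; no stereocentre is formed.

Step 11
Reactants: 19 but-2-yne-1,4-diol
Product: 20 4-{[tert-butyl(dimethyl)silyl]oxy}but-2-yn-1-ol
Conditions: NaH (1.0 equiv), THF, 0 °C; t-BuMe2SiCl (1.0 equiv), rt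
Reagents that add atoms: tert-butyldimethylsilyl chloride CC(C)(C)[Si](C)(C)Cl
Why: O-silylation of a symmetrical diol through its sparingly soluble monosodium alkoxide should stop at the monosilyl ether and so differentiates the two hydroxyl groups.

Step 12
Reactants: 20 4-{[tert-butyl(dimethyl)silyl]oxy}but-2-yn-1-ol
Product: 22 (2Z)-4-{[tert-butyl(dimethyl)silyl]oxy}-3-iodobut-2-en-1-ol, via alkenylalanate 21 (not isolated)
Conditions: NaAlH2(OCH2CH2OCH3)2 (1.5 equiv), THF, 0 °C → rt; then I2, −78 → 0 °C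
Reagents that add atoms: iodine II
Why: Hydroxyl-directed trans-hydroalumination of a 2-alkyn-1-ol delivers hydride to C14 and aluminium to C13 cis to CH2O in a five-membered chelate, and iodinolysis with retention gives the iodoalkene in which iodine (the later place of C12) is cis to C15.

Step 13
Reactants: 18 (4aR,8aS)-1-ethenyl-2,5,5,8a-tetramethyl-3,4,4a,5,6,7,8,8a-octahydronaphthalene; 22 (2Z)-4-{[tert-butyl(dimethyl)silyl]oxy}-3-iodobut-2-en-1-ol
Product: 24 (2E)-3-({[tert-butyl(dimethyl)silyl]oxy}methyl)-5-[(4aR,8aS)-2,5,5,8a-tetramethyl-3,4,4a,5,6,7,8,8a-octahydronaphthalen-1-yl]pent-2-en-1-ol, via alkylborane 23 (not isolated)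
Conditions: 9-BBN-H (1.2 equiv), THF, 0 °C → rt; then 22 (1.2 equiv), Pd(dppf)Cl2 (5 mol%), AsPh3 (10 mol%), Cs2CO3 (3 equiv), DMF/THF/H2O, rt
Reagents that add atoms: none
Why: Hydroboration with 9-BBN-H should take place only at the terminal CH2 of the monosubstituted vinyl group (anti-Markovnikov), and the B-alkyl Suzuki–Miyaura coupling with the alkenyl iodide proceeds with retention, so C12 ends cis to C15; the tetrasubstituted ring alkene and the free hydroxyl do not interfere.

Step 14
Reactants: 24 (2E)-3-({[tert-butyl(dimethyl)silyl]oxy}methyl)-5-[(4aR,8aS)-2,5,5,8a-tetramethyl-3,4,4a,5,6,7,8,8a-octahydronaphthalen-1-yl]pent-2-en-1-ol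
Product: 25 (2E)-3-({[tert-butyl(dimethyl)silyl]oxy}methyl)-5-[(4aR,8aS)-2,5,5,8a-tetramethyl-3,4,4a,5,6,7,8,8a-octahydronaphthalen-1-yl]pent-2-enal
Conditions: MnO2 (20 equiv), CH2Cl2, rt
Reagents that add atoms: none
Why: Allylic oxidation with MnO2 converts only the free C15 alcohol (the C21 oxygen is silylated) into the enal under neutral conditions that should not isomerise the C13=C14 bond.

Step 15
Reactants: 25 (2E)-3-({[tert-butyl(dimethyl)silyl]oxy}methyl)-5-[(4aR,8aS)-2,5,5,8a-tetramethyl-3,4,4a,5,6,7,8,8a-octahydronaphthalen-1-yl]pent-2-enal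
Product: 26 2-[(1E,3E)-4-({[tert-butyl(dimethyl)silyl]oxy}methyl)-6-[(4aR,8aS)-2,5,5,8a-tetramethyl-3,4,4a,5,6,7,8,8a-octahydronaphthalen-1-yl]hexa-1,3-dien-1-yl]-4,4,5,5-tetramethyl-1,3,2-dioxaborolane
Conditions: CH2(Bpin)2 (1.3 equiv), LiTMP (1.2 equiv), THF, 0 °C; then 25, −78 °C → rt
Reagents that add atoms: 2,2'-methylenebis(4,4,5,5-tetramethyl-1,3,2-dioxaborolane) CC1(C)OB(CB2OC(C)(C)C(C)(C)O2)OC1(C)C
Why: Boron-Wittig olefination (1,2-addition of the lithiated geminal bis(boronate) to the aldehyde and syn elimination of a boron–oxygen unit) should give the (E)-alkenyl boronate and so sets the C15=C16 geometry while adding C16.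

Step 16
Reactants: 26 2-[(1E,3E)-4-({[tert-butyl(dimethyl)silyl]oxy}methyl)-6-[(4aR,8aS)-2,5,5,8a-tetramethyl-3,4,4a,5,6,7,8,8a-octahydronaphthalen-1-yl]hexa-1,3-dien-1-yl]-4,4,5,5-tetramethyl-1,3,2-dioxaborolane; 27 4-bromofuran-2(5H)-one
Product: 28 4-[(1E,3E)-4-({[tert-butyl(dimethyl)silyl]oxy}methyl)-6-[(4aR,8aS)-2,5,5,8a-tetramethyl-3,4,4a,5,6,7,8,8a-octahydronaphthalen-1-yl]hexa-1,3-dien-1-yl]furan-2(5H)-one
Conditions: Pd(dppf)Cl2 (5 mol%), K3PO4 (3 equiv), THF/H2O 10:1, rt
Reagents that add atoms: none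
Why: Suzuki–Miyaura coupling of the dienyl boronate with the β-bromobutenolide, a vinylogous acyl bromide that adds readily to zerovalent palladium, joins C16 to C17 with retention of both alkene geometries under mildly basic conditions.

Step 17
Reactants: 28 4-[(1E,3E)-4-({[tert-butyl(dimethyl)silyl]oxy}methyl)-6-[(4aR,8aS)-2,5,5,8a-tetramethyl-3,4,4a,5,6,7,8,8a-octahydronaphthalen-1-yl]hexa-1,3-dien-1-yl]furan-2(5H)-one
Product: 29 4-[(1E,3E)-4-(hydroxymethyl)-6-[(4aR,8aS)-2,5,5,8a-tetramethyl-3,4,4a,5,6,7,8,8a-octahydronaphthalen-1-yl]hexa-1,3-dien-1-yl]furan-2(5H)-one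
Conditions: HF·pyridine, THF/pyridine, 0 °C → rt
Reagents that add atoms: none
Why: Fluoride-mediated cleavage of the primary silyl ether under buffered, non-basic conditions should leave the base-sensitive butenolide and the conjugated triene intact.

**Compound list**

1 | 5-chloropent-1-yne | C#CCCCCl | starting material
2 | lithium 5-chloropent-1-yn-1-ide | [Li]C#CCCCCl | intermediate (not isolated)
3 | 6-chlorohex-2-yn-1-ol | OCC#CCCCCl | intermediate
4 | 3-(3-chloropropyl)-4-(prop-1-en-2-yl)-2,5-dihydro-1,2-oxamagnesole (cyclic alkenylmagnesium alkoxide, Mg on C10 cis to CH2O) | ClCCCC1=C(C(C)=C)CO[Mg]1 | intermediate (not isolated)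
5 | (2Z)-6-chloro-3-iodo-2-(prop-1-en-2-yl)hex-2-en-1-ol (I cis to CH2OH) | OC/C(C(C)=C)=C(\I)CCCCl | intermediate
6 | (2E)-6-chloro-3-methyl-2-(prop-1-en-2-yl)hex-2-en-1-ol (CH3 cis to CH2OH, chloropropyl cis to isopropenyl) | OC/C(C(C)=C)=C(\C)CCCCl | intermediate
7 | 2-methylpropanenitrile | CC(C)C#N | starting material
8 | 2-lithio-2-methylpropanenitrile | [Li]C(C)(C)C#N | intermediate (not isolated)
9 | (6E)-8-hydroxy-2,2,6-trimethyl-7-(prop-1-en-2-yl)oct-6-enenitrile | OC/C(C(C)=C)=C(\C)CCCC(C)(C)C#N | intermediate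
10 | (2E)-8-imino-3,7,7-trimethyl-2-(prop-1-en-2-yl)oct-2-en-1-ol (aldimine, present as its N-aluminium derivative) | OC/C(C(C)=C)=C(\C)CCCC(C)(C)C=N | intermediate (not isolated)
11 | (6E)-8-hydroxy-2,2,6-trimethyl-7-(prop-1-en-2-yl)oct-6-enal | OC/C(C(C)=C)=C(\C)CCCC(C)(C)C=O | intermediate
12 | (2E,8E)-10-hydroxy-4,4,8-trimethyl-9-(prop-1-en-2-yl)deca-2,8-dienal | OC/C(C(C)=C)=C(\C)CCCC(C)(C)/C=C/C=O | intermediate
13 | 5-benzyl-2-tert-butyl-1-[(2E,8E)-10-hydroxy-4,4,8-trimethyl-9-(prop-1-en-2-yl)deca-2,8-dien-1-ylidene]-3-methyl-4-oxoimidazolidin-1-ium trifluoroacetate (ring centres as in the (2R,5R) catalyst) | CN1[C@H](C(C)(C)C)[N+](=C/C=C/C(C)(C)CCC/C(C)=C(/CO)C(C)=C)[C@H](Cc2ccccc2)C1=O.[O-]C(=O)C(F)(F)F | intermediate (not isolated)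
14 | 5-benzyl-2-tert-butyl-1-{[(1R,4aS,8aR)-4-(hydroxymethyl)-3,4a,8,8-tetramethyl-1,2,4a,5,6,7,8,8a-octahydronaphthalen-1-yl]methylidene}-3-methyl-4-oxoimidazolidin-1-ium trifluoroacetate (ring centres as in the (2R,5R) catalyst) | CC1=C(CO)[C@@]2(C)CCCC(C)(C)[C@H]2[C@H](C=[N+]3[C@@H](C(C)(C)C)N(C)C(=O)[C@H]3Cc4ccccc4)C1.[O-]C(=O)C(F)(F)F | intermediate (not isolated)
15 | (1R,4aS,8aR)-4-(hydroxymethyl)-3,4a,8,8-tetramethyl-1,2,4a,5,6,7,8,8a-octahydronaphthalene-1-carbaldehyde (5R,6R,10S in the numbering of the plan; cis-fused) | CC1=C(CO)[C@@]2(C)CCCC(C)(C)[C@H]2[C@H](C=O)C1 | intermediate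
16 | [(4aR,8aS)-2,5,5,8a-tetramethyl-3,4,4a,5,6,7,8,8a-octahydronaphthalen-1-yl]methanol | CC1=C(CO)[C@@]2(C)CCCC(C)(C)[C@H]2CC1 | intermediate
17 | (4aR,8aS)-2,5,5,8a-tetramethyl-3,4,4a,5,6,7,8,8a-octahydronaphthalene-1-carbaldehyde | CC1=C(C=O)[C@@]2(C)CCCC(C)(C)[C@H]2CC1 | intermediate
18 | (4aR,8aS)-1-ethenyl-2,5,5,8a-tetramethyl-3,4,4a,5,6,7,8,8a-octahydronaphthalene | CC1=C(C=C)[C@@]2(C)CCCC(C)(C)[C@H]2CC1 | intermediate
19 | but-2-yne-1,4-diol | OCC#CCO | starting material
20 | 4-{[tert-butyl(dimethyl)silyl]oxy}but-2-yn-1-ol | OCC#CCO[Si](C)(C)C(C)(C)C | intermediate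
21 | sodium 3-({[tert-butyl(dimethyl)silyl]oxy}methyl)-2,2-bis(2-methoxyethoxy)-2,5-dihydro-1,2-oxaaluminol-2-uide (cyclic alkenylalanate) | [Na+].COCCO[Al-]1(OCCOC)OCC=C1CO[Si](C)(C)C(C)(C)C | intermediate (not isolated)
22 | (2Z)-4-{[tert-butyl(dimethyl)silyl]oxy}-3-iodobut-2-en-1-ol (I cis to CH2OH) | OC/C=C(\I)CO[Si](C)(C)C(C)(C)C | intermediate
23 | 9-{2-[(4aR,8aS)-2,5,5,8a-tetramethyl-3,4,4a,5,6,7,8,8a-octahydronaphthalen-1-yl]ethyl}-9-borabicyclo[3.3.1]nonane | CC1=C(CCB3C4CCCC3CCC4)[C@@]2(C)CCCC(C)(C)[C@H]2CC1 | intermediate (not isolated)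
24 | (2E)-3-({[tert-butyl(dimethyl)silyl]oxy}methyl)-5-[(4aR,8aS)-2,5,5,8a-tetramethyl-3,4,4a,5,6,7,8,8a-octahydronaphthalen-1-yl]pent-2-en-1-ol (C12 cis to C15) | CC1=C(CC/C(=C\CO)CO[Si](C)(C)C(C)(C)C)[C@@]2(C)CCCC(C)(C)[C@H]2CC1 | intermediate
25 | (2E)-3-({[tert-butyl(dimethyl)silyl]oxy}methyl)-5-[(4aR,8aS)-2,5,5,8a-tetramethyl-3,4,4a,5,6,7,8,8a-octahydronaphthalen-1-yl]pent-2-enal | CC1=C(CC/C(=C\C=O)CO[Si](C)(C)C(C)(C)C)[C@@]2(C)CCCC(C)(C)[C@H]2CC1 | intermediate
26 | 2-[(1E,3E)-4-({[tert-butyl(dimethyl)silyl]oxy}methyl)-6-[(4aR,8aS)-2,5,5,8a-tetramethyl-3,4,4a,5,6,7,8,8a-octahydronaphthalen-1-yl]hexa-1,3-dien-1-yl]-4,4,5,5-tetramethyl-1,3,2-dioxaborolane | CC1=C(CC/C(=C\C=C\B3OC(C)(C)C(C)(C)O3)CO[Si](C)(C)C(C)(C)C)[C@@]2(C)CCCC(C)(C)[C@H]2CC1 | intermediate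
27 | 4-bromofuran-2(5H)-one | BrC1=CC(=O)OC1 | starting material
28 | 4-[(1E,3E)-4-({[tert-butyl(dimethyl)silyl]oxy}methyl)-6-[(4aR,8aS)-2,5,5,8a-tetramethyl-3,4,4a,5,6,7,8,8a-octahydronaphthalen-1-yl]hexa-1,3-dien-1-yl]furan-2(5H)-one | CC1=C(CC/C(=C\C=C\C3=CC(=O)OC3)CO[Si](C)(C)C(C)(C)C)[C@@]2(C)CCCC(C)(C)[C@H]2CC1 | intermediate
29 | 4-[(1E,3E)-4-(hydroxymethyl)-6-[(4aR,8aS)-2,5,5,8a-tetramethyl-3,4,4a,5,6,7,8,8a-octahydronaphthalen-1-yl]hexa-1,3-dien-1-yl]furan-2(5H)-one | CC1=C(CC/C(=C\C=C\C3=CC(=O)OC3)CO)[C@@]2(C)CCCC(C)(C)[C@H]2CC1 | target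

**Step count and risks**

Total step count: 17. Longest linear sequence: 15 steps (steps 1–10 and 13–17; steps 11 and 12 form the side branch).

Steps most likely to fail:

Step 7. The diene has a fully substituted terminus with the tether on the inside, so the cycloaddition may be too slow for iminium catalysis to turn over. An uncatalysed pathway could then erode the facial selectivity, and the acid co-catalyst could ionise the dienyl carbinol. The fallback replaces catalyst control by a covalently bound auxiliary and a strong Lewis acid; it sets out from 11 and comes back to the route at 15. Horner–Wadsworth–Emmons olefination of 11 with (4R)-4-benzyl-3-[2-(diethoxyphosphoryl)acetyl]-1,3-oxazolidin-2-one (LiCl, i-Pr2NEt, MeCN, rt) should give the imide (4R)-4-benzyl-3-[(2E,8E)-10-hydroxy-4,4,8-trimethyl-9-(prop-1-en-2-yl)deca-2,8-dienoyl]-1,3-oxazolidin-2-one F1. Treatment with Me2AlCl (2.5 equiv, one equivalent being used up by the hydroxyl; CH2Cl2, −30 °C) should form the chelated s-cis N-enoyl oxazolidinone, in which the benzyl group shields the C6-si face. The same tether-exo transition state then gives the cis-fused adduct (4R)-4-benzyl-3-{[(1R,4aS,8aR)-4-(hydroxymethyl)-3,4a,8,8-tetramethyl-1,2,4a,5,6,7,8,8a-octahydronaphthalen-1-yl]carbonyl}-1,3-oxazolidin-2-one F2. Lithium ethanethiolate (EtSH, n-BuLi, THF, 0 °C) cleaves the auxiliary to the thioester S-ethyl (1R,4aS,8aR)-4-(hydroxymethyl)-3,4a,8,8-tetramethyl-1,2,4a,5,6,7,8,8a-octahydronaphthalene-1-carbothioate F3. Fukuyama reduction (Et3SiH, Pd/C, acetone, rt) then gives 15.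

Step 8. Insertion of rhodium into the hindered secondary formyl group may be slow, and β-hydride elimination to a ring alkene may compete with reductive elimination. The fallback removes the carbon atom by a radical path; it sets out from 15 and comes back at 16. Pinnick oxidation (NaClO2, NaH2PO4, 2-methylbut-2-ene, t-BuOH/H2O) should give the acid (1R,4aS,8aR)-4-(hydroxymethyl)-3,4a,8,8-tetramethyl-1,2,4a,5,6,7,8,8a-octahydronaphthalene-1-carboxylic acid F4. Coupling with 1-hydroxypyridine-2(1H)-thione (N,N'-dicyclohexylcarbodiimide, CH2Cl2, dark) gives the thiohydroxamate ester 2-thioxopyridin-1(2H)-yl (1R,4aS,8aR)-4-(hydroxymethyl)-3,4a,8,8-tetramethyl-1,2,4a,5,6,7,8,8a-octahydronaphthalene-1-carboxylate F5. Barton reductive decarboxylation (2-methylpropane-2-thiol, visible light, benzene, rt) gives 16.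

Step 6. Olefination of the neopentyl-type aldehyde may stay incomplete at 80 °C, and at a higher temperature the triene may cyclise thermally before it meets the catalyst, which would give racemic material. The fallback forms the enal at low temperature by addition and hydrolysis; it sets out from 11 and comes back at 12. (Z)-2-Ethoxyethenyllithium, made from tributyl[(Z)-2-ethoxyethenyl]stannane and n-BuLi (THF, −78 °C), adds to 11 to give the carbinol (1Z,8E)-1-ethoxy-4,4,8-trimethyl-9-(prop-1-en-2-yl)deca-1,8-diene-3,10-diol F6. Dilute aqueous HCl in THF at 0 °C hydrolyses the enol ether with loss of the C5 hydroxyl and should give the (E)-enal 12.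

Further compounds
F1 | step 7 | (4R)-4-benzyl-3-[(2E,8E)-10-hydroxy-4,4,8-trimethyl-9-(prop-1-en-2-yl)deca-2,8-dienoyl]-1,3-oxazolidin-2-one | O=C1OC[C@@H](Cc2ccccc2)N1C(=O)/C=C/C(C)(C)CCC/C(C)=C(/CO)C(C)=C
F2 | step 7 | (4R)-4-benzyl-3-{[(1R,4aS,8aR)-4-(hydroxymethyl)-3,4a,8,8-tetramethyl-1,2,4a,5,6,7,8,8a-octahydronaphthalen-1-yl]carbonyl}-1,3-oxazolidin-2-one | CC1=C(CO)[C@@]2(C)CCCC(C)(C)[C@H]2[C@H](C(=O)N3[C@H](Cc4ccccc4)COC3=O)C1
F3 | step 7 | S-ethyl (1R,4aS,8aR)-4-(hydroxymethyl)-3,4a,8,8-tetramethyl-1,2,4a,5,6,7,8,8a-octahydronaphthalene-1-carbothioate | CC1=C(CO)[C@@]2(C)CCCC(C)(C)[C@H]2[C@H](C(=O)SCC)C1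
F4 | step 8 | (1R,4aS,8aR)-4-(hydroxymethyl)-3,4a,8,8-tetramethyl-1,2,4a,5,6,7,8,8a-octahydronaphthalene-1-carboxylic acid | CC1=C(CO)[C@@]2(C)CCCC(C)(C)[C@H]2[C@H](C(O)=O)C1
F5 | step 8 | 2-thioxopyridin-1(2H)-yl (1R,4aS,8aR)-4-(hydroxymethyl)-3,4a,8,8-tetramethyl-1,2,4a,5,6,7,8,8a-octahydronaphthalene-1-carboxylate | CC1=C(CO)[C@@]2(C)CCCC(C)(C)[C@H]2[C@H](C(=O)ON3C=CC=CC3=S)C1
F6 | step 6 | (1Z,8E)-1-ethoxy-4,4,8-trimethyl-9-(prop-1-en-2-yl)deca-1,8-diene-3,10-diol | OC/C(C(C)=C)=C(\C)CCCC(C)(C)C(O)/C=C\OCC
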